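**Retrosynthetic overview**
1. Target 13 ⇐ β-methoxy enone 11: acid removes all four MOM groups and closes the pyranone (O1–C2 bond). This is the only ring formed, and it is formed last.
2. 11 ⇐ aryl iodide 6 + CO + β-aryl enol ether 9: proposed new Pd-catalysed carbonylative C-acylation (C4a–C4 and C4–C3 bonds).
3. 6 ⇐ 2,3-dihydroxy-4-methoxybenzaldehyde 1: MOM protection, Baeyer–Villiger (CHO → OH), ortho-iodination, MOM protection.
4. 9 ⇐ 3-hydroxy-4,5-dimethoxybenzaldehyde 7: MOM protection, Wittig methoxymethylenation.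
5. Rings A and B are bought; ring C is built in step 8.

Assumption: the target has no stereocentre, so "single enantiomer" needs no stereocontrol; 9 and 11 are E/Z mixtures that converge in step 8 and are written without alkene geometry.

**Route**

Step 1
Reactants: 1 2,3-dihydroxy-4-methoxybenzaldehyde
Product: 2 4-methoxy-2,3-bis(methoxymethoxy)benzaldehyde
Conditions: MOMCl (3 equiv), i-Pr2NEt (4 equiv), CH2Cl2, 0 °C → rt
Reagents that add atoms: chloromethyl methyl ether (MOMCl), COCCl
Why: Williamson-type O-alkylation (MOM protection) of both phenols under amine base leaves the aldehyde untouched; no stereocentre is formed.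

Step 2
Reactants: 2 4-methoxy-2,3-bis(methoxymethoxy)benzaldehyde
Product: 4 4-methoxy-2,3-bis(methoxymethoxy)phenol, via aryl formate 3 (not isolated)
Conditions: mCPBA (1.3 equiv), CH2Cl2, 0 °C → rt; then K2CO3 (cat.), MeOH, rt
Reagents that add atoms: meta-chloroperoxybenzoic acid (mCPBA), OOC(=O)c1cccc(Cl)c1
Why: Baeyer–Villiger (Dakin-type) oxidation, in which the electron-rich aryl group with ortho and para alkoxy donors migrates in preference to hydrogen, and the formate is then methanolysed to the phenol.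

Step 3
Reactants: 4 4-methoxy-2,3-bis(methoxymethoxy)phenol
Product: 5 6-iodo-4-methoxy-2,3-bis(methoxymethoxy)phenol
Conditions: I2 (1.05 equiv), NaHCO3 (2 equiv), THF/H2O 1:1, 0 °C → rt
Reagents that add atoms: iodine, II
Why: Electrophilic aromatic iodination through the phenoxide goes to C6, the only free ortho position (para is blocked by OMe), which is far more activated than C5 next to the methoxy group.

Step 4
Reactants: 5 6-iodo-4-methoxy-2,3-bis(methoxymethoxy)phenol
Product: 6 1-iodo-5-methoxy-2,3,4-tris(methoxymethoxy)benzene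
Conditions: NaH (1.2 equiv), MOMCl (1.3 equiv), DMF, 0 °C → rt
Reagents that add atoms: chloromethyl methyl ether (MOMCl), COCCl
Why: Williamson O-alkylation of the sodium phenoxide masks the last free OH, so no nucleophilic phenol is present in the carbonylation step.

Step 5
Reactants: 7 3-hydroxy-4,5-dimethoxybenzaldehyde
Product: 8 3,4-dimethoxy-5-(methoxymethoxy)benzaldehyde
Conditions: MOMCl (1.5 equiv), i-Pr2NEt (2 equiv), CH2Cl2, 0 °C → rt
Reagents that add atoms: chloromethyl methyl ether (MOMCl), COCCl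
Why: Standard MOM protection of a phenol by O-alkylation; the aldehyde is inert to these conditions.

Step 6
Reactants: 8 3,4-dimethoxy-5-(methoxymethoxy)benzaldehyde
Product: 9 (E/Z)-1,2-dimethoxy-5-(2-methoxyethenyl)-3-(methoxymethoxy)benzene
Conditions: Ph3P(CH2OMe)Cl (1.4 equiv), KOt-Bu (1.4 equiv), THF, 0 °C → rt
Reagents that add atoms: (methoxymethyl)triphenylphosphonium chloride, COC[P+](c1ccccc1)(c1ccccc1)c1ccccc1.[Cl-]
Why: Wittig methoxymethylenation with the non-stabilised α-alkoxy ylide gives the enol ether as an E/Z mixture, and both isomers are used.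

Step 7
Reactants: 6 1-iodo-5-methoxy-2,3,4-tris(methoxymethoxy)benzene; 9 (E/Z)-1,2-dimethoxy-5-(2-methoxyethenyl)-3-(methoxymethoxy)benzene
Product: 11 (E/Z)-2-[3,4-dimethoxy-5-(methoxymethoxy)phenyl]-3-methoxy-1-[5-methoxy-2,3,4-tris(methoxymethoxy)phenyl]prop-2-en-1-one, via aroyl iodide 10 (not isolated)
Conditions: Pd(Pt-Bu3)2 (5 mol%), CO (4 atm), i-Pr2NEt (1.5 equiv), 9 (1.5 equiv), 4 Å MS, MeCN/PhMe 1:1, 70 °C
Reagents that add atoms: carbon monoxide, [C-]#[O+]
Why: Proposed new method: oxidative addition of Pd(0)/Pt-Bu3 into the C–I bond of 6, CO insertion and reversible acyl–iodide reductive elimination (favoured by the bulky phosphine) give aroyl iodide 10 in equilibrium with its acyl-Pd(II) iodide, and this strong acyl electrophile is attacked by enol ether 9 at the carbon β to oxygen (the aryl-bearing carbon, the site where β-methoxystyrenes are protonated), after which i-Pr2NEt removes the proton to give the β-methoxy enone with the C4a–C4 and C4–C3 bonds in place; the closest known reaction types are the Pd-catalysed carbonylative Heck acylation of terminal vinyl ethers to 3-alkoxy enones, the Pd-catalysed carbonylative Friedel–Crafts-type acylation of electron-rich heteroarenes through aroyl halides made in situ, and the Stork-type C-acylation of enol ethers and enamines by acid chlorides, none of which has been shown on a 1,2-disubstituted β-aryl enol ether.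

Step 8
Reactants: 11 (E/Z)-2-[3,4-dimethoxy-5-(methoxymethoxy)phenyl]-3-methoxy-1-[5-methoxy-2,3,4-tris(methoxymethoxy)phenyl]prop-2-en-1-one
Product: 13 7,8-dihydroxy-3-(3-hydroxy-4,5-dimethoxyphenyl)-6-methoxy-4H-chromen-4-one, via tetraphenol enone 12 (not isolated)
Conditions: HCl (3 M in MeOH), degassed, Ar, 50 °C
Reagents that add atoms: none
Why: Acid-catalysed acetal cleavage frees the four phenols, and the 2'-OH then closes the pyranone by oxa-Michael addition to the β-methoxy enone and elimination of methanol, the standard last stage of isoflavone synthesis from α-formyl deoxybenzoin equivalents; methyl ethers survive and no stereocentre is involved.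

**Compound list**
1 | 2,3-dihydroxy-4-methoxybenzaldehyde | O=Cc1ccc(OC)c(O)c1O | starting material
2 | 4-methoxy-2,3-bis(methoxymethoxy)benzaldehyde | O=Cc1ccc(OC)c(OCOC)c1OCOC | intermediate
3 | 4-methoxy-2,3-bis(methoxymethoxy)phenyl formate | O=COc1ccc(OC)c(OCOC)c1OCOC | intermediate
4 | 4-methoxy-2,3-bis(methoxymethoxy)phenol | Oc1ccc(OC)c(OCOC)c1OCOC | intermediate
5 | 6-iodo-4-methoxy-2,3-bis(methoxymethoxy)phenol | Oc1c(I)cc(OC)c(OCOC)c1OCOC | intermediate
6 | 1-iodo-5-methoxy-2,3,4-tris(methoxymethoxy)benzene | COCOc1c(I)cc(OC)c(OCOC)c1OCOC | intermediate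
7 | 3-hydroxy-4,5-dimethoxybenzaldehyde | O=Cc1cc(O)c(OC)c(OC)c1 | starting material
8 | 3,4-dimethoxy-5-(methoxymethoxy)benzaldehyde | O=Cc1cc(OCOC)c(OC)c(OC)c1 | intermediate
9 | 1,2-dimethoxy-5-(2-methoxyethenyl)-3-(methoxymethoxy)benzene, E/Z mixture | COC=Cc1cc(OCOC)c(OC)c(OC)c1 | intermediate
10 | 5-methoxy-2,3,4-tris(methoxymethoxy)benzoyl iodide | O=C(I)c1cc(OC)c(OCOC)c(OCOC)c1OCOC | intermediate
11 | 2-[3,4-dimethoxy-5-(methoxymethoxy)phenyl]-3-methoxy-1-[5-methoxy-2,3,4-tris(methoxymethoxy)phenyl]prop-2-en-1-one, E/Z mixture | COC=C(c1cc(OCOC)c(OC)c(OC)c1)C(=O)c1cc(OC)c(OCOC)c(OCOC)c1OCOC | intermediate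
12 | 2-(3-hydroxy-4,5-dimethoxyphenyl)-3-methoxy-1-(2,3,4-trihydroxy-5-methoxyphenyl)prop-2-en-1-one, E/Z mixture | COC=C(c1cc(O)c(OC)c(OC)c1)C(=O)c1cc(OC)c(O)c(O)c1O | intermediate
13 | 7,8-dihydroxy-3-(3-hydroxy-4,5-dimethoxyphenyl)-6-methoxy-4H-chromen-4-one (CNP0115098.0, achiral) | COc1cc2c(=O)c(-c3cc(O)c(OC)c(OC)c3)coc2c(O)c1O | target

**Summary**
Total steps: 8. Longest linear sequence: 6 (steps 1, 2, 3, 4, 7, 8); steps 5 and 6 form the second branch.

**Three steps most likely to fail**

Step 7 (proposed new carbonylative acylation). The risks are Heck-type insertion with the opposite regiochemistry, non-carbonylative coupling, and hydrolysis or reduction of the acyl species. The fallback uses known chemistry only, sets out from 6 and comes back to the route at 13. Iodine–magnesium exchange on 6 with i-PrMgCl·LiCl (THF, −20 °C) gives the aryl Grignard reagent [5-methoxy-2,3,4-tris(methoxymethoxy)phenyl]magnesium chloride F1. Quenching with N-methoxy-N-methylacetamide gives the acetophenone 1-[5-methoxy-2,3,4-tris(methoxymethoxy)phenyl]ethan-1-one F2. Claisen–Schmidt condensation of F2 with aldehyde 8 (KOH, EtOH, rt) gives the chalcone (E)-3-[3,4-dimethoxy-5-(methoxymethoxy)phenyl]-1-[5-methoxy-2,3,4-tris(methoxymethoxy)phenyl]prop-2-en-1-one F3. The classical oxidative 1,2-aryl migration of F3 with Tl(NO3)3·3H2O in MeOH/HC(OMe)3 gives the racemic β-keto acetal 2-[3,4-dimethoxy-5-(methoxymethoxy)phenyl]-3,3-dimethoxy-1-[5-methoxy-2,3,4-tris(methoxymethoxy)phenyl]propan-1-one F4; its stereocentre is lost on ring closure. Under the conditions of step 8 (HCl, MeOH, 50 °C), F4 loses its MOM groups and cyclises to 13.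

Step 3 (ortho-iodination of a very electron-rich 4-alkoxyphenol). The risks are oxidation to quinone and some attack at C5. The fallback replaces electrophilic substitution by directed metalation, sets out from 4 and comes back at 6. Phenol 4 is first MOM-protected (NaH, MOMCl, DMF) to 1-methoxy-2,3,4-tris(methoxymethoxy)benzene F5. Directed ortho-lithiation (n-BuLi, TMEDA, THF, −78 → 0 °C) next to the terminal OMOM group, a stronger director than OMe, gives the aryllithium [5-methoxy-2,3,4-tris(methoxymethoxy)phenyl]lithium F6. Quenching with I2 gives 6 directly, so step 4 is no longer needed.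

Step 8 (one-pot global deprotection and ring closure). The risks are incomplete cyclisation, ring alkylation by formaldehyde equivalents, and air oxidation of the 7,8-catechol. The fallback separates ring closure from deprotection with an orthogonal silyl group, sets out from 5 and comes back at 13. TBSCl/imidazole (DMF) converts 5 to the silyl ether tert-butyl[6-iodo-4-methoxy-2,3-bis(methoxymethoxy)phenoxy]dimethylsilane F7. The conditions of step 7 with 9 take F7 through the aroyl iodide 2-[(tert-butyldimethylsilyl)oxy]-5-methoxy-3,4-bis(methoxymethoxy)benzoyl iodide F8 to the enone 1-[2-[(tert-butyldimethylsilyl)oxy]-5-methoxy-3,4-bis(methoxymethoxy)phenyl]-2-[3,4-dimethoxy-5-(methoxymethoxy)phenyl]-3-methoxyprop-2-en-1-one F9. TBAF (THF, 0 °C) frees the phenoxide, which cyclises by addition–elimination to the stable, chromatographable isoflavone 3-[3,4-dimethoxy-5-(methoxymethoxy)phenyl]-6-methoxy-7,8-bis(methoxymethoxy)-4H-chromen-4-one F10. Removal of the three remaining MOM groups from F10 (HCl/MeOH, or ZnBr2/n-PrSH in CH2Cl2) gives 13.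

**Further compounds**
F1 | step 7 | [5-methoxy-2,3,4-tris(methoxymethoxy)phenyl]magnesium chloride | COCOc1c([Mg]Cl)cc(OC)c(OCOC)c1OCOC
F2 | step 7 | 1-[5-methoxy-2,3,4-tris(methoxymethoxy)phenyl]ethan-1-one | CC(=O)c1cc(OC)c(OCOC)c(OCOC)c1OCOC
F3 | step 7 | (E)-3-[3,4-dimethoxy-5-(methoxymethoxy)phenyl]-1-[5-methoxy-2,3,4-tris(methoxymethoxy)phenyl]prop-2-en-1-one | O=C(/C=C/c1cc(OCOC)c(OC)c(OC)c1)c1cc(OC)c(OCOC)c(OCOC)c1OCOC
F4 | step 7 | 2-[3,4-dimethoxy-5-(methoxymethoxy)phenyl]-3,3-dimethoxy-1-[5-methoxy-2,3,4-tris(methoxymethoxy)phenyl]propan-1-one, racemic | COC(OC)C(c1cc(OCOC)c(OC)c(OC)c1)C(=O)c1cc(OC)c(OCOC)c(OCOC)c1OCOC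
F5 | step 3 | 1-methoxy-2,3,4-tris(methoxymethoxy)benzene | COCOc1ccc(OC)c(OCOC)c1OCOC
F6 | step 3 | [5-methoxy-2,3,4-tris(methoxymethoxy)phenyl]lithium | [Li]c1cc(OC)c(OCOC)c(OCOC)c1OCOC
F7 | step 8 | tert-butyl[6-iodo-4-methoxy-2,3-bis(methoxymethoxy)phenoxy]dimethylsilane | COCOc1c(O[Si](C)(C)C(C)(C)C)c(I)cc(OC)c1OCOC
F8 | step 8 | 2-[(tert-butyldimethylsilyl)oxy]-5-methoxy-3,4-bis(methoxymethoxy)benzoyl iodide | O=C(I)c1cc(OC)c(OCOC)c(OCOC)c1O[Si](C)(C)C(C)(C)C
F9 | step 8 | 1-[2-[(tert-butyldimethylsilyl)oxy]-5-methoxy-3,4-bis(methoxymethoxy)phenyl]-2-[3,4-dimethoxy-5-(methoxymethoxy)phenyl]-3-methoxyprop-2-en-1-one, E/Z mixture | COC=C(c1cc(OCOC)c(OC)c(OC)c1)C(=O)c1cc(OC)c(OCOC)c(OCOC)c1O[Si](C)(C)C(C)(C)C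
F10 | step 8 | 3-[3,4-dimethoxy-5-(methoxymethoxy)phenyl]-6-methoxy-7,8-bis(methoxymethoxy)-4H-chromen-4-one | COCOc1c(OCOC)c(OC)cc2c(=O)c(-c3cc(OCOC)c(OC)c(OC)c3)coc12
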